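## Structural features

- The target is a 2,3,4‑trisubstituted tetrahydrofuran, numbered here O1, C2, C3, C4, C5. C2 carries a 4‑hydroxy‑3‑methoxyphenyl (guaiacyl) ring directly, C3 carries the C9 methylene whose oxygen is acylated by (R)‑2‑methylbutanoic acid, C4 carries a guaiacylmethyl group (benzylic carbon C7′), and C5 is an unsubstituted CH2. It is the 9‑O‑ester of (−)‑lariciresinol.
- The three ring stereocentres are contiguous, (2R,3S,4S): the aryl group on C2 is trans to C9, and C9 is cis to C7′. A fourth, isolated (R) centre sits α to the ester carbonyl.
- The C2–O1 bond is a para‑hydroxybenzylic ether. Acid ionises it, which can epimerise C2 or let the second arene capture the cation to give an aryltetralin.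
- The two phenols compete with the C9 hydroxyl in any acylation, and the ester is open to basic hydrolysis and α‑epimerisation.
- The real difficulty is the absolute and relative control of the adjacent carbon‑substituted centres C3 and C4. The ring itself is not the problem, and C2 can be left to thermodynamics because its trans arrangement is the stable one.
- The feature exploited is that C2 and C7′ both sit at the oxidation level and substitution pattern of the aldehyde carbon of vanillin, and they flank the C3–C4 bond. The chain C9–C3–C4–C5 is a four‑carbon unit oxygenated at both ends, i.e. a butenolide with C9 as carbonyl, C3 as α‑carbon, C4 as β‑carbon and C5 as acetal carbon.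
- Because the lactone ring (C9, C3, C4, C5) and the final ether ring (C2, C3, C4, C5) share only C3–C4–C5, a 3,4‑trans lactone becomes the 3,4‑cis tetrahydrofuran.

## Logic of the disconnections

**18 ⇒ 17.** The two aryl O–H bonds are traced back to aryl O–Si bonds. The phenols must be masked while the C9 ester is made. The gain is full chemoselectivity in the acylation. The demand is a deprotection that spares the ester, its α‑centre and the benzylic C2–O1 bond, which points to buffered fluoride.

**17 ⇒ 15 + 16.** The acyl C–O9 bond is cut. The acid part is a small chiral‑pool piece, so the cut is convergent and leaves a lignan alcohol with a single free hydroxyl. The forward step must acylate a primary alcohol without epimerising the α‑centre of the acid.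

**15 ⇒ 14.** The O1–C2 bond is cut. C2 is benzylic and para‑oxygenated, so it can be closed through a cation, and its configuration is then set by the neighbouring C3 under equilibrium. This removes the ring and one stereocentre from the problem and leaves an open‑chain triol in which only C3 and C4 matter. The forward step must close with the C5 hydroxyl (five‑membered ring) rather than the C9 hydroxyl (four‑membered ring), and must stop before the second arene attacks the cation.

**14 ⇒ 13.** Two C–S bonds are put back on C7′. The thioketal is what allows C7′ to act as a carbanion earlier on. The demand is a desulfurisation that tolerates a benzylic alcohol and aryl silyl ethers. Placing it after the hydride reduction means no carbonyl group is exposed to the borohydride medium.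

**13 ⇒ 12.** The C9 and C5 hydroxyls are reconnected as a lactone whose C5 is an acetal bearing the chiral auxiliary. This gives a rigid five‑membered ring that can relay stereochemistry, and it differentiates the two ends. The demand is that one hydride reagent reduces both C9 and C5, releases the auxiliary and leaves C3 untouched.

**12 ⇒ 9 + 6 + 8.** The C4–C7′ and C2–C3 bonds are cut. This is the strategic cut: both aryl‑bearing carbons come from the same aldehyde, once as an acyl‑anion equivalent (9) and once as the electrophile (8), added across the double bond of 6. The skeleton falls to three simple pieces. The forward step needs 1,4‑ rather than 1,2‑addition, attack anti to the C5 alkoxy group, and anti trapping of the enolate.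

**9 ⇒ 8 ⇒ 7.** The thioketal C–S bonds and then the O–Si bond are cut. One silylated aldehyde serves both roles, so the branch is two steps. Triisopropylsilyl is chosen because the ether must survive n‑BuLi, LiAlH4 and methanolic borohydride, where a phenolic tert‑butyldimethylsilyl ether is at risk. Fluoride still removes it at the end.

**6 ⇒ 3 + 4 ⇒ 1.** The acetal C5–O bond is cut, then the hydroxybutenolide is traced to a furan by oxidative loss of the formyl carbon. The auxiliary is a cheap terpene alcohol and the furan is a bulk chemical. The demand is that the acetal diastereomers can be separated; the acetal carbon epimerises under acid and one diastereomer crystallises.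

## Other disconnections considered

**Alternative 1:** The cut is the ring bond C3–C4, with the C7′–H bond formed in the same event. The precursor is the erythro epoxy cinnamyl ether A2, built from the silylated aldehyde A1 by way of an aryl vinyl carbinol, an asymmetric epoxidation with kinetic resolution, and O‑alkylation with a cinnamyl partner.
- Forward key step: Cp2TiCl (from Cp2TiCl2 and Zn) opens the oxirane homolytically to the C3 radical with the titanium‑bound oxygen on C9. The radical adds 5‑exo‑trig to the styrene, and the benzylic C7′ radical is reduced by a second equivalent of trivalent titanium and protonated. The product would be the bis‑silyl lariciresinol A3.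
- In its favour: A3 is the direct analogue of 15 with the C9 hydroxyl already free. The ring and the C3 and C4 centres arise in one step. No auxiliary has to be removed and no sulfur is used. C2 is installed beforehand and never passes through a cation, which is better than the chosen plan on that point.
- Step economy: the longest linear sequence to A3 would be about five steps, against six to 15 in the chosen plan, so the alternative is slightly better here.
- Against it: the absolute configuration rests on a kinetic resolution of an acid‑labile, electron‑rich carbinol, which discards half the material. The etherification of a secondary epoxy alcohol under base invites epoxide migration. The C3/C4 relationship is decided in an early radical transition state, so 3,4‑cis versus 3,4‑trans control is inherently partial and cannot be corrected later. In the chosen plan the same relationship comes from a sterically enforced anti addition on a ring.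
- Further points against: two different aryl building blocks are needed, so the identity of the two guaiacyl units is not used. The titanium reagent is stoichiometric and Lewis acidic towards a benzylic ether.
- The end game (esterification, desilylation) is equal in both plans.

**Alternative 2:** The cuts are C2–C3 and the O1–C5 bond, the latter as a lactone acyl–oxygen bond. The allylboronate must be the 4‑silyloxy‑substituted Z butenoate A4; an unsubstituted but‑2‑enoate would leave a methyl group where C9 needs its oxygen.
- Forward key step: aldehyde A1 and A4 react under chiral phosphoric acid catalysis through a closed chair transition state. The Z geometry translates into the anti adduct, and the borate alkoxide lactonises to the trans methylene lactone A5.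
- In its favour: chirality comes from a catalyst rather than a stoichiometric auxiliary, which is better than the chosen plan. C2 and C3 are set together and kinetically, so C2 does not depend on a later cation equilibration, also better. Both plans draw C2 from the same kind of aldehyde, which is equal.
- Against it: C4 and the C7′–aryl bond are still missing after the key step. They would come from conjugate addition of an aryl nucleophile to the methylene group, followed by protonation on the face opposite the C3 substituent. That epimer is the less stable one and sits α to a carbonyl, so it can be lost.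
- Further points against: an electron‑rich aldehyde paired with an ester‑deactivated allylboronate is the least reactive combination for this reaction. A4 needs its own multi‑step preparation. The lactone carbonyl C5 must be reduced to CH2 in two steps, and the primary silyl ether must be cleaved selectively beside two aryl silyl ethers.
- Step economy: about six steps would follow the key step, against five in the chosen plan, and the total would be clearly longer.

**Alternative 3:** The cuts are C2–C3 and C4–C5. Ring oxygen O1 and its two flanking carbons are delivered as a C–O–C dipole to C3=C4 of the enantiomeric butenolide A7. The butenolide is used in the opposite sense to the chosen plan: its carbonyl is C9 and its acetal carbon becomes C7′.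
- Forward key step: fluoride removes the silyl group from the α‑chloro silylmethyl ether A6 with loss of chloride. The carbonyl ylide adds across the butenolide anti to the menthyloxy group, carbanion terminus to the β‑carbon, to give the cis‑fused bicycle A8 with the aryl group exo.
- In its favour: the tetrahydrofuran and the relative configuration of C2, C3 and C4 (cis fusion is 3,4‑cis, exo aryl is 2,3‑trans) appear in one neutral step. No later ring closure is needed and no cation forms at C2, which is better than the chosen plan on ring construction. The auxiliary is of the same class and derives from the cheaper (−)‑menthol, which is equal or slightly better.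
- Against it: C7′ emerges as an acetal carbon without its aryl group. A second aryl–carbon bond and a benzylic deoxygenation must follow, the latter beside the equally benzylic C2–O1 bond. C9 remains at the acid level and must be reduced.
- Further points against: A6 is moisture‑sensitive and, coming from an electron‑rich aldehyde, ionises easily. The exo/endo preference of a non‑stabilised ylide is not assured and cannot be corrected afterwards.
- Step economy: about seven steps would follow the key step, so the alternative is worse. The chosen plan delivers C7′ with its aryl group attached and needs only a desulfurisation to reach the right oxidation level.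

Key step: step 5

Assumptions: the carbinol carbon (future C2) of 12, 13 and 14 is written without configuration, because both epimers are expected to form in step 5 and both should converge in step 8. The phenols are carried as triisopropylsilyl ethers throughout.

## Route

Step 1
Reactants: 1 furfural
Product: 3 5-hydroxyfuran-2(5H)-one (racemic hemiacetal), via furfural endoperoxide 2 (not isolated)
Conditions: O2, methylene blue (cat.), MeOH, visible light, 20 °C
Reagents that add atoms: dioxygen, O=O
Why: Dye‑sensitised photooxygenation: singlet oxygen adds [4+2] across C2/C5 of the furan, and methanolysis of endoperoxide 2 expels the formyl carbon as methyl formate, leaving the hydroxybutenolide; the hemiacetal centre is racemic and is dealt with in step 2.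

Step 2
Reactants: 3 5-hydroxyfuran-2(5H)-one; 4 (1S,2R,5S)-(+)-menthol
Product: 6 (5S)-5-[(1S,2R,5S)-menthyloxy]furan-2(5H)-one, via C5-epimeric acetal mixture 5 (not isolated)
Conditions: camphorsulfonic acid (cat.), toluene, reflux, Dean–Stark; crystallisation from petroleum ether, mother liquor re‑equilibrated with acid and recrystallised
Reagents that add atoms: none
Why: Acid‑catalysed acetalisation of the cyclic hemiacetal with removal of water; the acetal carbon epimerises under the same acid and the (5S) diastereomer from (+)-menthol is the one that crystallises, so C5 is set by crystallisation of diastereomers with recycling.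

Step 3
Reactants: 7 vanillin
Product: 8 3-methoxy-4-(triisopropylsilyloxy)benzaldehyde
Conditions: TIPSCl, imidazole, DMF, 20 °C
Reagents that add atoms: triisopropylsilyl chloride, CC(C)[Si](Cl)(C(C)C)C(C)C
Why: Imidazole‑promoted silylation of a phenol; the triisopropylsilyl ether is chosen because it should withstand n‑BuLi, LiAlH4 and methanolic borohydride later on and still fall to fluoride at the end.

Step 4
Reactants: 8 3-methoxy-4-(triisopropylsilyloxy)benzaldehyde
Product: 9 2-[3-methoxy-4-(triisopropylsilyloxy)phenyl]-1,3-dithiane
Conditions: HS(CH2)3SH, BF3·OEt2 (cat.), CH2Cl2, 0 °C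
Reagents that add atoms: propane-1,3-dithiol, SCCCS
Why: Lewis‑acid‑catalysed thioacetalisation of an aromatic aldehyde; the hindered aryl silyl ether should tolerate catalytic BF3·OEt2 at 0 °C, and no stereocentre is formed.

Step 5
Reactants: 9 2-[3-methoxy-4-(triisopropylsilyloxy)phenyl]-1,3-dithiane; 6 (5S)-5-[(1S,2R,5S)-menthyloxy]furan-2(5H)-one; 8 3-methoxy-4-(triisopropylsilyloxy)benzaldehyde
Product: 12 (3R,4S,5S)-3-{hydroxy[3-methoxy-4-(triisopropylsilyloxy)phenyl]methyl}-4-{2-[3-methoxy-4-(triisopropylsilyloxy)phenyl]-1,3-dithian-2-yl}-5-[(1S,2R,5S)-menthyloxy]dihydrofuran-2(3H)-one (carbinol epimers), via lithiated dithiane 10 (not isolated), via lithium lactone enolate 11 (not isolated)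
Conditions: n-BuLi, THF, −78 → −30 °C; then 6, −78 °C; then 8, −78 °C; AcOH quench at −78 °C
Reagents that add atoms: none
Why: n‑BuLi removes the doubly sulfur‑stabilised benzylic proton of 9, and the soft, hindered carbanion 10 adds 1,4 to butenolide 6; the closest known reaction type is the tandem conjugate addition–enolate trapping of lithiated 2‑aryl‑1,3‑dithianes on γ‑alkoxybutenolides. The menthyloxy group on C5 blocks its own face of the flat five‑membered acceptor, so C7′ bonds to C4 on the opposite face and C4 is set as S by the acetal centre. The lithium enolate 11 then adds to the non‑enolisable aldehyde 8 in an aldol reaction through a closed, lithium‑bridged transition state on the face away from the fully substituted dithianyl group, which sets C3 trans to C4. The carbinol centre is only weakly controlled and may form as a mixture, which is acceptable because it is reset in step 8. No ring closes; two skeletal bonds (C4–C7′ and C2–C3) and three stereocentres are created. The step needs 1,4‑ over 1,2‑addition, which the delocalised, bulky thioketal anion in THF at −78 °C should secure. It also needs C‑attack without retro‑aldol, which the lithium counter‑ion and the cold acetic acid quench should secure. Neither electrophile can quench 11 by proton transfer, because 8 has no α‑hydrogen.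

Step 6
Reactants: 12 the aldol lactone of step 5
Product: 13 (2S,3S)-2-{hydroxy[3-methoxy-4-(triisopropylsilyloxy)phenyl]methyl}-3-{2-[3-methoxy-4-(triisopropylsilyloxy)phenyl]-1,3-dithian-2-yl}butane-1,4-diol (carbinol epimers)
Conditions: LiAlH4, THF, 0 → 20 °C; H2O/NaOH work‑up
Reagents that add atoms: none
Why: Hydride reduction of a lactone acyl acetal: C9 is reduced to CH2OH, the freed C5 hemiacetal alkoxide collapses to the aldehyde with loss of the menthyl oxide and is reduced in turn; the thioketal and the aryl silyl ethers are inert and C3 and C4 are not touched.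

Step 7
Reactants: 13 the dithianyl triol
Product: 14 (2S,3S)-2-{hydroxy[3-methoxy-4-(triisopropylsilyloxy)phenyl]methyl}-3-[3-methoxy-4-(triisopropylsilyloxy)benzyl]butane-1,4-diol (carbinol epimers)
Conditions: NiCl2·6H2O, NaBH4, MeOH–THF, 0 °C
Reagents that add atoms: none
Why: Reductive desulfurisation with nickel boride made in the flask cleaves both benzylic C–S bonds and turns C7′ into CH2; with no carbonyl group left, retro‑aldol and carbonyl reduction cannot interfere, and no stereocentre is touched.

Step 8
Reactants: 14 the triol
Product: 15 [(2R,3S,4S)-4-[3-methoxy-4-(triisopropylsilyloxy)benzyl]-2-[3-methoxy-4-(triisopropylsilyloxy)phenyl]tetrahydrofuran-3-yl]methanol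
Conditions: camphorsulfonic acid (cat.), CH2Cl2, 0 °C
Reagents that add atoms: none
Why: Acid ionises only the benzylic carbinol to a para‑silyloxy‑stabilised cation, and the C5 hydroxyl closes the five‑membered ether (cationic cycloetherification), whereas the C9 hydroxyl could only give an oxetane; the aryl group settles trans to the C3 substituent in the less crowded and reversible closure, so both carbinol epimers should converge on (2R) while C3 and C4 stay fixed.

Step 9
Reactants: 15 the bis‑silyl lariciresinol; 16 (R)-2-methylbutanoic acid
Product: 17 [(2R,3S,4S)-4-[3-methoxy-4-(triisopropylsilyloxy)benzyl]-2-[3-methoxy-4-(triisopropylsilyloxy)phenyl]tetrahydrofuran-3-yl]methyl (2R)-2-methylbutanoate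
Conditions: DCC, DMAP (cat.), CH2Cl2, 0 → 20 °C
Reagents that add atoms: none
Why: Steglich esterification of the only free hydroxyl, a primary alcohol; a simple α‑alkyl acid with catalytic DMAP at low temperature should keep its (R) centre.

Step 10
Reactants: 17 the bis‑silyl ester
Product: 18 [(2R,3S,4S)-4-(4-hydroxy-3-methoxybenzyl)-2-(4-hydroxy-3-methoxyphenyl)tetrahydrofuran-3-yl]methyl (2R)-2-methylbutanoate (target)
Conditions: TBAF, AcOH, THF, 0 °C
Reagents that add atoms: none
Why: Fluoride cleavage of aryl silyl ethers; buffering with acetic acid keeps the phenoxides protonated so that the ester and its α‑centre are not exposed to base, and the medium is too weakly acidic to ionise C2–O1.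

## Compound list

1 | furfural | O=Cc1ccco1 | starting material
2 | 2,3,7-trioxabicyclo[2.2.1]hept-5-ene-1-carbaldehyde (furfural endoperoxide, racemic) | O=CC12OOC(C=C1)O2 | intermediate (not isolated)
3 | 5-hydroxyfuran-2(5H)-one (racemic) | O=C1C=CC(O)O1 | intermediate
4 | (1S,2R,5S)-(+)-menthol | C[C@H]1CC[C@@H]([C@H](C1)O)C(C)C | starting material
5 | 5-[(1S,2R,5S)-menthyloxy]furan-2(5H)-one, mixture of C5 epimers | O=C1C=CC(O[C@H]2C[C@@H](C)CC[C@@H]2C(C)C)O1 | intermediate (not isolated)
6 | (5S)-5-[(1S,2R,5S)-menthyloxy]furan-2(5H)-one | O=C1C=C[C@@H](O[C@H]2C[C@@H](C)CC[C@@H]2C(C)C)O1 | intermediate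
7 | vanillin | COc1cc(C=O)ccc1O | starting material
8 | 3-methoxy-4-(triisopropylsilyloxy)benzaldehyde | COc1cc(C=O)ccc1O[Si](C(C)C)(C(C)C)C(C)C | intermediate
9 | 2-[3-methoxy-4-(triisopropylsilyloxy)phenyl]-1,3-dithiane | COc1cc(C2SCCCS2)ccc1O[Si](C(C)C)(C(C)C)C(C)C | intermediate
10 | 2-lithio-2-[3-methoxy-4-(triisopropylsilyloxy)phenyl]-1,3-dithiane | COc1cc(C2([Li])SCCCS2)ccc1O[Si](C(C)C)(C(C)C)C(C)C | intermediate (not isolated)
11 | lithium (4S,5S)-4-{2-[3-methoxy-4-(triisopropylsilyloxy)phenyl]-1,3-dithian-2-yl}-5-[(1S,2R,5S)-menthyloxy]-4,5-dihydrofuran-2-olate | [Li]OC1=C[C@H](C2(c3ccc(O[Si](C(C)C)(C(C)C)C(C)C)c(OC)c3)SCCCS2)[C@@H](O[C@H]4C[C@@H](C)CC[C@@H]4C(C)C)O1 | intermediate (not isolated)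
12 | (3R,4S,5S)-3-{hydroxy[3-methoxy-4-(triisopropylsilyloxy)phenyl]methyl}-4-{2-[3-methoxy-4-(triisopropylsilyloxy)phenyl]-1,3-dithian-2-yl}-5-[(1S,2R,5S)-menthyloxy]dihydrofuran-2(3H)-one, carbinol epimers | O=C1[C@@H](C(O)c2ccc(O[Si](C(C)C)(C(C)C)C(C)C)c(OC)c2)[C@H](C3(c4ccc(O[Si](C(C)C)(C(C)C)C(C)C)c(OC)c4)SCCCS3)[C@@H](O[C@H]5C[C@@H](C)CC[C@@H]5C(C)C)O1 | intermediate
13 | (2S,3S)-2-{hydroxy[3-methoxy-4-(triisopropylsilyloxy)phenyl]methyl}-3-{2-[3-methoxy-4-(triisopropylsilyloxy)phenyl]-1,3-dithian-2-yl}butane-1,4-diol, carbinol epimers | OC[C@@H](C(O)c1ccc(O[Si](C(C)C)(C(C)C)C(C)C)c(OC)c1)[C@H](C2(c3ccc(O[Si](C(C)C)(C(C)C)C(C)C)c(OC)c3)SCCCS2)CO | intermediate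
14 | (2S,3S)-2-{hydroxy[3-methoxy-4-(triisopropylsilyloxy)phenyl]methyl}-3-[3-methoxy-4-(triisopropylsilyloxy)benzyl]butane-1,4-diol, carbinol epimers | OC[C@@H](C(O)c1ccc(O[Si](C(C)C)(C(C)C)C(C)C)c(OC)c1)[C@H](Cc1ccc(O[Si](C(C)C)(C(C)C)C(C)C)c(OC)c1)CO | intermediate
15 | [(2R,3S,4S)-4-[3-methoxy-4-(triisopropylsilyloxy)benzyl]-2-[3-methoxy-4-(triisopropylsilyloxy)phenyl]tetrahydrofuran-3-yl]methanol | OC[C@@H]1[C@H](Cc2ccc(O[Si](C(C)C)(C(C)C)C(C)C)c(OC)c2)CO[C@H]1c1ccc(O[Si](C(C)C)(C(C)C)C(C)C)c(OC)c1 | intermediate
16 | (R)-2-methylbutanoic acid | CC[C@@H](C)C(=O)O | starting material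
17 | [(2R,3S,4S)-4-[3-methoxy-4-(triisopropylsilyloxy)benzyl]-2-[3-methoxy-4-(triisopropylsilyloxy)phenyl]tetrahydrofuran-3-yl]methyl (2R)-2-methylbutanoate | CC[C@@H](C)C(=O)OC[C@@H]1[C@H](Cc2ccc(O[Si](C(C)C)(C(C)C)C(C)C)c(OC)c2)CO[C@H]1c1ccc(O[Si](C(C)C)(C(C)C)C(C)C)c(OC)c1 | intermediate
18 | [(2R,3S,4S)-4-(4-hydroxy-3-methoxybenzyl)-2-(4-hydroxy-3-methoxyphenyl)tetrahydrofuran-3-yl]methyl (2R)-2-methylbutanoate | CC[C@@H](C)C(=O)OC[C@@H]1[C@H](Cc2ccc(O)c(OC)c2)CO[C@H]1c1ccc(O)c(OC)c1 | target

## Step count and least certain steps

Total step count: 10. Longest linear sequence: 8 steps (steps 1, 2, 5, 6, 7, 8, 9, 10; the branch through steps 3 and 4 is equally long).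

**Step 5 (key step).** The most likely failure is at the aldol stage. Enolate 11 is flanked by a fully substituted carbon and aldehyde 8 is deactivated by its para oxygen, so the aldolate may revert before the quench and return the simple conjugate adduct. Some 1,2‑addition of 10, or proton abstraction at C5, could also erode the first stage.
Fallback (acylation then reduction, from 6, 8 and 9, returning at 12):
- The conjugate addition is run as before but quenched with acid to give (4S,5S)-4-{2-[3-methoxy-4-(triisopropylsilyloxy)phenyl]-1,3-dithian-2-yl}-5-[(1S,2R,5S)-menthyloxy]dihydrofuran-2(3H)-one F1.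
- Aldehyde 8 is oxidised (NaClO2, NaH2PO4, 2‑methylbut‑2‑ene) to 3-methoxy-4-(triisopropylsilyloxy)benzoic acid F2, which carbonyldiimidazole converts into 1-[3-methoxy-4-(triisopropylsilyloxy)benzoyl]imidazole F3.
- Deprotonation of F1 with LiN(i‑Pr)2 (two equivalents, THF, −78 °C) and C‑acylation with F3 should give the 3,4‑trans (3R,4S,5S)-3-[3-methoxy-4-(triisopropylsilyloxy)benzoyl] keto lactone F4. The step is driven forward because the product is held as its stabilised enolate.
- Reduction of the ketone with NaBH4 and CeCl3·7H2O in MeOH–THF at −40 °C leads back to 12 as a carbinol mixture, which is as acceptable as before.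

**Step 8.** The cation may over‑react. Acid strong enough to ionise the para‑silyloxybenzylic alcohol can also drive six‑ring capture by the second arene or loss of the C3 proton. If conditions are too mild, re‑ionisation may be too slow to equilibrate C2 fully.
Fallback (closure at the free‑phenol stage and a protecting‑group‑free end game, from 14, returning at 18):
- Desilylation of 14 with TBAF gives (2S,3S)-2-[hydroxy(4-hydroxy-3-methoxyphenyl)methyl]-3-(4-hydroxy-3-methoxybenzyl)butane-1,4-diol F6.
- Its para‑hydroxybenzylic alcohol should ionise through the neutral quinone methide in dilute aqueous acetic acid near room temperature. Under these conditions hydroxyl addition is expected to outrun arene attack, and the product is (−)-lariciresinol F7.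
- A Mitsunobu esterification of F7 with 16 (PPh3, diisopropyl azodicarboxylate, THF, 0 °C) activates only the aliphatic alcohol. It leaves the phenols alone because the acid is never activated, and gives 18 directly.

**Step 7.** Desulfurisation may be incomplete at the hindered, fully substituted benzylic carbon. The electron‑rich benzylic C–OH bond may be hydrogenolysed on the nickel surface, and the polar triol may be retained on the nickel residue.
Fallback (homolytic desulfurisation at the lactone stage, from 12, returning at 14):
- Bu3SnH and AIBN in toluene at 110 °C should cleave both C–S bonds by a radical chain that leaves benzylic C–O bonds alone. The product is (3R,4S,5S)-3-{hydroxy[3-methoxy-4-(triisopropylsilyloxy)phenyl]methyl}-4-[3-methoxy-4-(triisopropylsilyloxy)benzyl]-5-[(1S,2R,5S)-menthyloxy]dihydrofuran-2(3H)-one F5.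
- LiAlH4 in THF then reduces lactone and acetal to 14.

**Step 9.** The α‑centre of the acid may partly epimerise through the acylpyridinium or a ketene, and a branched acid may rearrange to the N‑acylurea.
Fallback (from 15, returning at 17): Mitsunobu esterification of 15 with 16 (PPh3, diisopropyl azodicarboxylate, THF, 0 °C). The alcohol is activated and the carboxylate acts as nucleophile, so the acyl carbon next to the stereocentre is never activated. No compound outside the route is formed (entry F0).

## Further compounds

F1 | step 5 | (4S,5S)-4-{2-[3-methoxy-4-(triisopropylsilyloxy)phenyl]-1,3-dithian-2-yl}-5-[(1S,2R,5S)-menthyloxy]dihydrofuran-2(3H)-one | O=C1C[C@H](C2(c3ccc(O[Si](C(C)C)(C(C)C)C(C)C)c(OC)c3)SCCCS2)[C@@H](O[C@H]4C[C@@H](C)CC[C@@H]4C(C)C)O1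
F2 | step 5 | 3-methoxy-4-(triisopropylsilyloxy)benzoic acid | COc1cc(C(=O)O)ccc1O[Si](C(C)C)(C(C)C)C(C)C
F3 | step 5 | 1-[3-methoxy-4-(triisopropylsilyloxy)benzoyl]imidazole | COc1cc(C(=O)n2ccnc2)ccc1O[Si](C(C)C)(C(C)C)C(C)C
F4 | step 5 | (3R,4S,5S)-3-[3-methoxy-4-(triisopropylsilyloxy)benzoyl]-4-{2-[3-methoxy-4-(triisopropylsilyloxy)phenyl]-1,3-dithian-2-yl}-5-[(1S,2R,5S)-menthyloxy]dihydrofuran-2(3H)-one | O=C1[C@@H](C(=O)c2ccc(O[Si](C(C)C)(C(C)C)C(C)C)c(OC)c2)[C@H](C3(c4ccc(O[Si](C(C)C)(C(C)C)C(C)C)c(OC)c4)SCCCS3)[C@@H](O[C@H]5C[C@@H](C)CC[C@@H]5C(C)C)O1
F5 | step 7 | (3R,4S,5S)-3-{hydroxy[3-methoxy-4-(triisopropylsilyloxy)phenyl]methyl}-4-[3-methoxy-4-(triisopropylsilyloxy)benzyl]-5-[(1S,2R,5S)-menthyloxy]dihydrofuran-2(3H)-one, carbinol epimers | O=C1[C@@H](C(O)c2ccc(O[Si](C(C)C)(C(C)C)C(C)C)c(OC)c2)[C@H](Cc2ccc(O[Si](C(C)C)(C(C)C)C(C)C)c(OC)c2)[C@@H](O[C@H]3C[C@@H](C)CC[C@@H]3C(C)C)O1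
F6 | step 8 | (2S,3S)-2-[hydroxy(4-hydroxy-3-methoxyphenyl)methyl]-3-(4-hydroxy-3-methoxybenzyl)butane-1,4-diol, carbinol epimers | OC[C@@H](C(O)c1ccc(O)c(OC)c1)[C@H](Cc1ccc(O)c(OC)c1)CO
F7 | step 8 | (−)-lariciresinol, [(2R,3S,4S)-4-(4-hydroxy-3-methoxybenzyl)-2-(4-hydroxy-3-methoxyphenyl)tetrahydrofuran-3-yl]methanol | OC[C@@H]1[C@H](Cc2ccc(O)c(OC)c2)CO[C@H]1c1ccc(O)c(OC)c1
F0 | step 9 | none | none
A1 | alternative 1 | 4-(tert-butyldimethylsilyloxy)-3-methoxybenzaldehyde | COc1cc(C=O)ccc1O[Si](C)(C)C(C)(C)C
A2 | alternative 1 | (2R)-2-[(S)-{[(2E)-3-[4-(tert-butyldimethylsilyloxy)-3-methoxyphenyl]prop-2-en-1-yl]oxy}[4-(tert-butyldimethylsilyloxy)-3-methoxyphenyl]methyl]oxirane | COc1cc(/C=C/CO[C@H]([C@H]2CO2)c2ccc(O[Si](C)(C)C(C)(C)C)c(OC)c2)ccc1O[Si](C)(C)C(C)(C)C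
A3 | alternative 1 | [(2R,3S,4S)-4-[4-(tert-butyldimethylsilyloxy)-3-methoxybenzyl]-2-[4-(tert-butyldimethylsilyloxy)-3-methoxyphenyl]tetrahydrofuran-3-yl]methanol | OC[C@@H]1[C@H](Cc2ccc(O[Si](C)(C)C(C)(C)C)c(OC)c2)CO[C@H]1c1ccc(O[Si](C)(C)C(C)(C)C)c(OC)c1
A4 | alternative 2 | methyl (2Z)-4-(tert-butyldimethylsilyloxy)-2-[(4,4,5,5-tetramethyl-1,3,2-dioxaborolan-2-yl)methyl]but-2-enoate | COC(=O)/C(CB1OC(C)(C)C(C)(C)O1)=C\CO[Si](C)(C)C(C)(C)C
A5 | alternative 2 | (4S,5R)-5-[4-(tert-butyldimethylsilyloxy)-3-methoxyphenyl]-4-[(tert-butyldimethylsilyloxy)methyl]-3-methylidenedihydrofuran-2(3H)-one | O=C1O[C@@H](c2ccc(O[Si](C)(C)C(C)(C)C)c(OC)c2)[C@H](CO[Si](C)(C)C(C)(C)C)C1=C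
A6 | alternative 3 | tert-butyl{4-[chloro(trimethylsilylmethoxy)methyl]-2-methoxyphenoxy}dimethylsilane (racemic) | COc1cc(C(Cl)OC[Si](C)(C)C)ccc1O[Si](C)(C)C(C)(C)C
A7 | alternative 3 | (5R)-5-[(1R,2S,5R)-menthyloxy]furan-2(5H)-one | O=C1C=C[C@H](O[C@@H]2C[C@H](C)CC[C@H]2C(C)C)O1
A8 | alternative 3 | cis-fused 8-[4-(tert-butyldimethylsilyloxy)-3-methoxyphenyl]-4-[(1R,2S,5R)-menthyloxy]-3,7-dioxabicyclo[3.3.0]octan-2-one, aryl exo | O=C1O[C@@H](O[C@@H]3C[C@H](C)CC[C@H]3C(C)C)[C@@H]2CO[C@@H](c4ccc(O[Si](C)(C)C(C)(C)C)c(OC)c4)[C@H]12
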